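Each new flask was to be read at 10 d, later than the last blue reading at 8.00 d, so I had to count forward from the readings.

| setting | blue | ochre | green | eta | beta | gamma |
|---|---|---|---|---|---|---|
| G | 0.25 M | 0.25 M | 0.25 M | 0.25 M | 0.25 M | 0.25 M |
| J | 1.1 equiv | 2.2 equiv | 5.7 equiv | 1.20 equiv | 2.40 equiv | 4.80 equiv |
| Z | 0.125 M | 0.125 M | 0.125 M | 0.125 M | 0.125 M | 0.125 M |
| remark | run made earlier | run made earlier | run made earlier |  |  |  |
| time |  |  |  | 10 d | 10 d | 10 d |

- blue (time / d: G / %, D / %): 0.625: 71, 6; 1.67: 51, 7; 3.00: 37, 1; 5.00: 24, 2; 8.00: 14, 2
- ochre (time / d: G / %, D / %): 0.625: 60, 12; 1.04: 43, 10; 2.08: 23, 3; 4.00: 9, 3; 8.00: 0, 3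
- green (time / d: G / %, D / %): 0.625: 31, 24; 1.67: 5, 2; 3.00: 0, 0; 5.00: 0, 2; 8.00: 2, 0

(scatter of a reading: 2 percentage points)

- part of the G that has reacted at the end, eta
- part of the G that has reacted at the end, beta
- part of the G that has reacted at the end, gamma
- what raising the equivalents of J from its lowest to its highest value here does to the part of the G that has reacted (changes below 5 percentage points count as none) (no change / it rises / it falls)



I read the G column of each table as a rate, taking the logarithm of the ratio of neighbouring readings over the time between them. Going down the blue table, this rate fell from 0.317 d⁻¹ between the first two readings to 0.180 d⁻¹ between the last two. Eta's 1.20 equiv lies nearest blue's 1.1 equiv, so I continued blue at that last rate. The 2.00 d up to the reading then held 0.359 turnovers, a turnover count being the natural logarithm of c_G before over c_G after. From the blue reading of 14%, that left about 9.78% of G, so I committed to 90.2% reacted for eta, a figure that carries the scatter of the readings.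

The ochre table, nearest to beta, ended its useful column at 9% after 4.00 d, at a rate of 0.489 d⁻¹. The remaining time held 2.93 turnovers, which left about 0.481% of G in beta. The green table, nearest to gamma, gave 1.75 d⁻¹, and I counted 14.5 turnovers after its reading of 5%, so I took gamma as complete. So I expected a rise of about 9.8 percentage points from eta to gamma, more than the 5 points that counts.

The forecast gave 92% for eta (87% to 96%), above my figure, then 99.7% and 100%, with “Beta and gamma should be essentially complete” and the verdict it rises.

The flasks gave 88.5%, 99.4% and >99.9%, and the verdict was it rises, a change of 12 points.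

    G + J → X + D (k = 0.0606 M⁻¹ h⁻¹)
    J + X ⇌ L, settled at all times (K = 33000 M⁻¹)
    G + Z → Q (k = 0.0672 M⁻¹ h⁻¹)
    D → E (k = 0.143 h⁻¹)

Eta held G at 22.5% after 5.00 d and 11.5% at 10.0 d. Its last stretch therefore held 0.671 turnovers, or 0.134 d⁻¹, slower than the 0.180 d⁻¹ behind my 0.359. Beta's same stretch held 2.16 turnovers, and G, the limiting reagent there, ended at 0.604% with J at 35.4% of its own charge.

Readings and results are calculated on assumed constants; noise was put on by code.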